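**Retrosynthetic overview**
1. Target 14 comes from the (S)-tetralone 13 by removal of three MOM groups.
2. 13 comes from the achiral α-chloroketone 12 by closing the C2–C3 bond of the tetralone (the CH2 alpha to the ketone joined to the CH2 beside the stereocenter). The reaction is a photoenzymatic 6-endo radical cyclization in a flavin-dependent ene-reductase, and the enzyme sets C4 by hydrogen-atom transfer.
3. Enabling feature: the C1 ketone makes C2 an alpha-keto radical site (from C2–Cl). C4 is flanked by benzene ring A and the naphthalene, so a C3=C4 1,1-diarylethene takes that radical at C3 and leaves a doubly benzylic, prochiral radical at C4. C1 and C4 are ortho on ring A, so a six-membered ring results.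
4. 12 comes from aryl bromide 10 (Br–Li exchange, chloroacetyl Weinreb amide); 10 from ketone 9 (Wittig); 9 from naphthyllithium 7 and bromoaldehyde 3 (addition, oxidation).
5. Ring order: ring A and the naphthalene are bought (1 and 4); the only ring formed is the cyclohexanone ring of the tetralone, in step 9.

Key step: step 9

Assumption: the facial sense of the enzymatic hydrogen-atom transfer cannot be predicted for this substrate; an (S)-selective member is taken to be found by screening a panel of ene-reductases of the old yellow enzyme family (with directed evolution if needed), since enantiocomplementary members of this family are common.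

**Route**

Step 1
Reactants: 1 2-bromo-3-hydroxy-4-methoxybenzaldehyde (2-bromoisovanillin)
Product: 2 2-bromo-3,4-dihydroxybenzaldehyde
Conditions: BBr3 (2.5 equiv), CH2Cl2, −78 °C → rt; then H2O
Reagents that add atoms: none
Why: BBr3-mediated aryl methyl ether cleavage frees the catechol, so that both ring-A oxygens can carry the same acid-labile group and no methyl ether other than the naphthyl one reaches the end of the route.

Step 2
Reactants: 2 2-bromo-3,4-dihydroxybenzaldehyde
Product: 3 2-bromo-3,4-bis(methoxymethoxy)benzaldehyde
Conditions: MOMCl (2.5 equiv), iPr2NEt (3 equiv), CH2Cl2, 0 °C → rt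
Reagents that add atoms: chloromethyl methyl ether (MOMCl), COCCl
Why: O-alkylation of both phenols (Williamson-type acetal formation) gives small protecting groups that are stable to organolithiums and base and fall off together in acid.

Step 3
Reactants: 4 5-methoxynaphthalen-1-ol
Product: 5 4-bromo-5-methoxynaphthalen-1-ol
Conditions: NBS (1.0 equiv), MeCN, −20 → 0 °C, dark
Reagents that add atoms: N-bromosuccinimide (NBS), O=C1CCC(=O)N1Br
Why: Electrophilic aromatic bromination should go para to the free hydroxyl, the strongest activator, which places bromine at C4 peri to the methoxy group; one equivalent at low temperature should hold it at the monobromide.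

Step 4
Reactants: 5 4-bromo-5-methoxynaphthalen-1-ol
Product: 6 1-bromo-8-methoxy-4-(methoxymethoxy)naphthalene
Conditions: MOMCl (1.3 equiv), iPr2NEt (1.6 equiv), CH2Cl2, 0 °C → rt
Reagents that add atoms: chloromethyl methyl ether (MOMCl), COCCl
Why: MOM protection (O-alkylation) masks the acidic, oxidation-prone naphthol before halogen–lithium exchange.

Step 5
Reactants: 6 1-bromo-8-methoxy-4-(methoxymethoxy)naphthalene; 3 2-bromo-3,4-bis(methoxymethoxy)benzaldehyde
Product: 8 racemic (2-bromo-3,4-bis(methoxymethoxy)phenyl)[8-methoxy-4-(methoxymethoxy)naphthalen-1-yl]methanol, via naphthyllithium 7 (not isolated)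
Conditions: n-BuLi (1.05 equiv), THF, −78 °C; then 3, −78 → 0 °C; then H2O
Reagents that add atoms: none
Why: Bromine–lithium exchange gives a 1-naphthyllithium chelated by the peri methoxy group, and its 1,2-addition to the aldehyde should be faster than exchange with the aryl bromide of 3; the carbinol center forms racemic and is erased in step 6.

Step 6
Reactants: 8 racemic (2-bromo-3,4-bis(methoxymethoxy)phenyl)[8-methoxy-4-(methoxymethoxy)naphthalen-1-yl]methanol
Product: 9 (2-bromo-3,4-bis(methoxymethoxy)phenyl)[8-methoxy-4-(methoxymethoxy)naphthalen-1-yl]methanone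
Conditions: Dess–Martin periodinane (1.3 equiv), pyridine, CH2Cl2, 0 °C → rt
Reagents that add atoms: none
Why: Dess–Martin oxidation of the doubly benzylic secondary alcohol runs under near-neutral conditions that spare the MOM acetals and the aryl bromide.

Step 7
Reactants: 9 (2-bromo-3,4-bis(methoxymethoxy)phenyl)[8-methoxy-4-(methoxymethoxy)naphthalen-1-yl]methanone
Product: 10 1-[1-(2-bromo-3,4-bis(methoxymethoxy)phenyl)ethenyl]-8-methoxy-4-(methoxymethoxy)naphthalene
Conditions: Ph3PCH3Br (3 equiv), KOtBu (2.8 equiv), THF, 0 °C; then 9, 65 °C
Reagents that add atoms: methyltriphenylphosphonium bromide, C[P+](c1ccccc1)(c1ccccc1)c1ccccc1.[Br-]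
Why: Wittig methylenation of the non-enolizable diaryl ketone with the small ylide Ph3P=CH2 installs the 1,1-diarylethene, with heating to offset the twisted, electron-rich carbonyl.

Step 8
Reactants: 10 1-[1-(2-bromo-3,4-bis(methoxymethoxy)phenyl)ethenyl]-8-methoxy-4-(methoxymethoxy)naphthalene
Product: 12 2-chloro-1-[6-{1-[8-methoxy-4-(methoxymethoxy)naphthalen-1-yl]ethenyl}-2,3-bis(methoxymethoxy)phenyl]ethan-1-one, via aryllithium 11 (not isolated)
Conditions: t-BuLi (2.0 equiv), Et2O, −78 °C; then ClCH2C(O)N(OMe)Me, −78 → −20 °C; then AcOH, −78 °C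
Reagents that add atoms: 2-chloro-N-methoxy-N-methylacetamide, CON(C)C(=O)CCl
Why: Bromine–lithium exchange at −78 °C should outrun carbolithiation of the twisted diarylethene, and the aryllithium acylates the Weinreb amide to a stable tetrahedral chelate that releases the α-chloroketone only on quench (Weinreb ketone synthesis).

Step 9
Reactants: 12 2-chloro-1-[6-{1-[8-methoxy-4-(methoxymethoxy)naphthalen-1-yl]ethenyl}-2,3-bis(methoxymethoxy)phenyl]ethan-1-one
Product: 13 (4S)-4-[8-methoxy-4-(methoxymethoxy)naphthalen-1-yl]-7,8-bis(methoxymethoxy)-3,4-dihydronaphthalen-1(2H)-one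
Conditions: flavin-dependent ene-reductase (old yellow enzyme family, (S)-selective variant from a GluER/OYE1/NostocER panel), NADP+ (cat.), GDH, D-glucose, Tris buffer pH 8/DMSO 9:1, cyan LEDs (ca. 500 nm), 25 °C, N2
Reagents that add atoms: none
Why: Proposed new method: in the active site the ketone of 12 is hydrogen-bonded above the reduced flavin (FMNH2), and cyan-light excitation of this charge-transfer complex moves one electron to the C–Cl bond, which fragments to chloride and an electrophilic alpha-keto radical at C2. The radical adds to the unsubstituted CH2 terminus (C3) of the ortho 1,1-diarylethene and closes the cyclohexanone ring in the 6-endo-trig mode, the only ring formed. The resulting doubly benzylic C4 radical takes a hydrogen atom from N5–H of the flavin semiquinone on the face that the chiral pocket leaves open, so the (S) stereocenter is set by the enzyme (catalyst control), and NADPH regenerated by GDH/glucose returns the flavin to FMNH2. The closest known reaction type is the photoenzymatic ene-reductase cyclization of alpha-chloroamides onto tethered 1,1-disubstituted alkenes, together with the intermolecular hydroalkylation of alpha-substituted styrenes by alpha-halocarbonyl compounds in the same enzymes; not yet shown are an aryl alpha-chloroketone tether, a 6-endo closure to a tetralone and a radical bearing two aryl groups. The step needs 6-endo over 5-exo closure, secured by the diaryl-substituted C4 (blocked, and giving only a primary radical in the exo mode), cyclization before premature hydrogen-atom transfer, secured by the ortho relationship of the two arms on ring A, and face selectivity, which no small hydrogen-atom donor offers for such a radical.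

Step 10
Reactants: 13 (4S)-4-[8-methoxy-4-(methoxymethoxy)naphthalen-1-yl]-7,8-bis(methoxymethoxy)-3,4-dihydronaphthalen-1(2H)-one
Product: 14 (4S)-7,8-dihydroxy-4-(4-hydroxy-8-methoxynaphthalen-1-yl)-3,4-dihydronaphthalen-1(2H)-one
Conditions: HCl (cat.), degassed MeOH, 0 → 40 °C, N2
Reagents that add atoms: none
Why: Acid-catalysed acetal cleavage (transacetalisation to dimethoxymethane) removes all three MOM groups while the aryl methyl ether is inert, and the stereocenter, gamma to the ketone, cannot epimerise by enolisation.

**Compound list**
1 | 2-bromo-3-hydroxy-4-methoxybenzaldehyde | O=Cc1ccc(OC)c(O)c1Br | starting material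
2 | 2-bromo-3,4-dihydroxybenzaldehyde | O=Cc1ccc(O)c(O)c1Br | intermediate
3 | 2-bromo-3,4-bis(methoxymethoxy)benzaldehyde | O=Cc1ccc(OCOC)c(OCOC)c1Br | intermediate
4 | 5-methoxynaphthalen-1-ol | COc1cccc2c(O)cccc12 | starting material
5 | 4-bromo-5-methoxynaphthalen-1-ol | COc1cccc2c(O)ccc(Br)c12 | intermediate
6 | 1-bromo-8-methoxy-4-(methoxymethoxy)naphthalene | COc1cccc2c(OCOC)ccc(Br)c12 | intermediate
7 | [8-methoxy-4-(methoxymethoxy)naphthalen-1-yl]lithium (formed in the flask) | COc1cccc2c(OCOC)ccc([Li])c12 | intermediate
8 | racemic (2-bromo-3,4-bis(methoxymethoxy)phenyl)[8-methoxy-4-(methoxymethoxy)naphthalen-1-yl]methanol | COc1cccc2c(OCOC)ccc(C(O)c3ccc(OCOC)c(OCOC)c3Br)c12 | intermediate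
9 | (2-bromo-3,4-bis(methoxymethoxy)phenyl)[8-methoxy-4-(methoxymethoxy)naphthalen-1-yl]methanone | COc1cccc2c(OCOC)ccc(C(=O)c3ccc(OCOC)c(OCOC)c3Br)c12 | intermediate
10 | 1-[1-(2-bromo-3,4-bis(methoxymethoxy)phenyl)ethenyl]-8-methoxy-4-(methoxymethoxy)naphthalene | COc1cccc2c(OCOC)ccc(C(=C)c3ccc(OCOC)c(OCOC)c3Br)c12 | intermediate
11 | [6-{1-[8-methoxy-4-(methoxymethoxy)naphthalen-1-yl]ethenyl}-2,3-bis(methoxymethoxy)phenyl]lithium (formed in the flask) | COc1cccc2c(OCOC)ccc(C(=C)c3ccc(OCOC)c(OCOC)c3[Li])c12 | intermediate
12 | 2-chloro-1-[6-{1-[8-methoxy-4-(methoxymethoxy)naphthalen-1-yl]ethenyl}-2,3-bis(methoxymethoxy)phenyl]ethan-1-one | COc1cccc2c(OCOC)ccc(C(=C)c3ccc(OCOC)c(OCOC)c3C(=O)CCl)c12 | intermediate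
13 | (4S)-4-[8-methoxy-4-(methoxymethoxy)naphthalen-1-yl]-7,8-bis(methoxymethoxy)-3,4-dihydronaphthalen-1(2H)-one | COc1cccc2c(OCOC)ccc([C@@H]3CCC(=O)c4c3ccc(OCOC)c4OCOC)c12 | intermediate
14 | (4S)-7,8-dihydroxy-4-(4-hydroxy-8-methoxynaphthalen-1-yl)-3,4-dihydronaphthalen-1(2H)-one | COc1cccc2c(O)ccc([C@@H]3CCC(=O)c4c3ccc(O)c4O)c12 | target

**Step count**
Total steps: 10. Longest linear sequence: 8 steps (1 → 2 → 3 → 8 → 9 → 10 → 12 → 13 → 14; the branch from 4 is equally long).

**Steps most likely to fail**

1. Step 9 (proposed new method). The bulky substrate may bind poorly in the active site and turn over slowly, the alpha-keto radical may take a hydrogen atom before it cyclizes (hydrodechlorination), or the terminating hydrogen-atom transfer may discriminate the faces weakly. The fallback sets out from 12 and returns at 13. Slow addition of Bu3SnH/AIBN to 12 at high dilution (PhH, 80 °C) should bring about the same 6-endo radical cyclization without stereocontrol and give the racemic tris-MOM tetralone F1. Preparative chiral SFC on a polysaccharide phase should then separate 13 from the (4R)-enantiomer F2, which is discarded.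

2. Step 8. The alkyllithium may add to the diarylethene (carbolithiation) in competition with exchange, or the hindered aryllithium may deprotonate the Weinreb amide and end up protonated instead of acylated. The fallback sets out from 10 and returns at 12. Stille coupling of 10 with tributyl(1-ethoxyvinyl)stannane (Pd(PPh3)4, CuI, CsF, DMF, 80 °C) should give the aryl enol ether 1-[1-(2-(1-ethoxyethenyl)-3,4-bis(methoxymethoxy)phenyl)ethenyl]-8-methoxy-4-(methoxymethoxy)naphthalene F3. Its enol ether, far more nucleophilic than the twisted diarylethene, should be chlorinated selectively by NCS in THF/H2O at 0 °C to release 12.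

3. Step 7. Ylide addition to the twisted, electron-rich, ortho- and peri-hindered carbonyl may be slow or incomplete, and prolonged heating with base may degrade the material. The fallback sets out from 9 and returns at 10. Addition of MeMgBr/CeCl3 (THF, 0 °C) should give the tertiary carbinol racemic 1-(2-bromo-3,4-bis(methoxymethoxy)phenyl)-1-[8-methoxy-4-(methoxymethoxy)naphthalen-1-yl]ethan-1-ol F4. Dehydration of this doubly benzylic alcohol with catalytic PPTS (toluene, 60 °C) should give 10, with water as the only thing lost.

Further compounds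
F1 | step 9 | racemic 4-[8-methoxy-4-(methoxymethoxy)naphthalen-1-yl]-7,8-bis(methoxymethoxy)-3,4-dihydronaphthalen-1(2H)-one | COc1cccc2c(OCOC)ccc(C3CCC(=O)c4c3ccc(OCOC)c4OCOC)c12
F2 | step 9 | (4R)-4-[8-methoxy-4-(methoxymethoxy)naphthalen-1-yl]-7,8-bis(methoxymethoxy)-3,4-dihydronaphthalen-1(2H)-one | COc1cccc2c(OCOC)ccc([C@H]3CCC(=O)c4c3ccc(OCOC)c4OCOC)c12
F3 | step 8 | 1-[1-(2-(1-ethoxyethenyl)-3,4-bis(methoxymethoxy)phenyl)ethenyl]-8-methoxy-4-(methoxymethoxy)naphthalene | COc1cccc2c(OCOC)ccc(C(=C)c3ccc(OCOC)c(OCOC)c3C(=C)OCC)c12
F4 | step 7 | racemic 1-(2-bromo-3,4-bis(methoxymethoxy)phenyl)-1-[8-methoxy-4-(methoxymethoxy)naphthalen-1-yl]ethan-1-ol | COc1cccc2c(OCOC)ccc(C(C)(O)c3ccc(OCOC)c(OCOC)c3Br)c12
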